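**Plan**
1. Retrosynthetic cuts, in order (locants of the hexacosanolide name: C1 = lactone C=O, C22 = ketone, C26 = OCH2): (i) the C15–S bond of a temporary phenylsulfonyl group; (ii) the C16–C17 bond, with C17–C22 joined again, which turns the 27-membered keto lactone into the ester of a 1-substituted cyclohexanol; (iii) the ester bond C1–O; (iv) the two C–C bonds at C22 (C5 bis-Grignard reagent + δ-valerolactone) and, on the acid, C15–S (terminal alkyne + thiol).
2. Enabling feature: the ketone carbon C22 and C17 are bridged by C18–C21, so C17–C22 form a six-membered carbocycle when C22 is held at the tertiary-alcohol level. β-Scission of the C22–O radical of that cyclohexanol gives the C22 ketone and a primary radical at C17, exactly where the large ring must close.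
3. Forward order: the six-membered ring is made first (step 1), the acceptor chain is attached through the ester (steps 2–4), then one event opens the six-membered ring and closes the 27-membered ring at C16–C17 (step 5). The sulfone helper is removed last (step 6).
4. Stereochemistry: the target has no stereocentre. The only one on the way, C15 of the sulfone, is racemic and is erased in step 6.

Key step: step 5

Remark: radicals and activated-acyl species that exist only within a mechanism are described in the Why lines and are not numbered; the bis-Grignard reagent, made in a separate operation, is numbered.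

**Step 1**
Reactants: 1 1,5-dibromopentane; 2 oxan-2-one (δ-valerolactone)
Product: 4 1-(4-hydroxybutyl)cyclohexan-1-ol, via pentane-1,5-diylbis(magnesium bromide) 3 (not isolated)
Conditions: Mg (2.4 equiv), THF, reflux; then 2 added slowly, 0 °C → rt; H2O quench
Reagents that add atoms: none
Why: Double Grignard addition to a lactone: the first C–Mg terminus opens the lactone to a ketone, which the second terminus captures intramolecularly in a six-membered ring closure, leaving the lactone oxygen as the primary alcohol.

**Step 2**
Reactants: 5 hexadec-15-ynoic acid
Product: 6 15-(phenylsulfanyl)hexadec-15-enoic acid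
Conditions: PhSH (1.1 equiv), Pd(OAc)2 (3 mol %), THF, 40 °C
Reagents that add atoms: thiophenol, Sc1ccccc1
Why: Pd-thiolate-catalysed Markovnikov hydrothiolation of a terminal alkyne: syn-thiopalladation places sulfur on the internal carbon C15 and protonolysis by the thiol should release the 1,1-disubstituted vinyl sulfide, the free acid being tolerated.

**Step 3**
Reactants: 6 15-(phenylsulfanyl)hexadec-15-enoic acid; 4 1-(4-hydroxybutyl)cyclohexan-1-ol
Product: 7 4-(1-hydroxycyclohexyl)butyl 15-(phenylsulfanyl)hexadec-15-enoate
Conditions: EDC·HCl (1.3 equiv), DMAP (0.1 equiv), CH2Cl2, 0 °C → rt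
Reagents that add atoms: none
Why: Steglich-type carbodiimide esterification, in which the primary hydroxyl should be acylated selectively because the tertiary cyclohexanol is far too hindered to react with the acyl-pyridinium intermediate.

**Step 4**
Reactants: 7 4-(1-hydroxycyclohexyl)butyl 15-(phenylsulfanyl)hexadec-15-enoate
Product: 8 4-(1-hydroxycyclohexyl)butyl 15-(phenylsulfonyl)hexadec-15-enoate
Conditions: mCPBA (2.3 equiv), CH2Cl2, 0 °C → rt
Reagents that add atoms: mCPBA, O=C(OO)c1cccc(Cl)c1
Why: Peracid oxidation of a sulfide to the sulfone: sulfur should be oxidised twice much faster than the C=C bond, which is electron-poor after the first oxygen transfer, and the tertiary alcohol and ester are inert.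

**Step 5**
Reactants: 8 4-(1-hydroxycyclohexyl)butyl 15-(phenylsulfonyl)hexadec-15-enoate
Product: 9 (±)-15-(phenylsulfonyl)-22-oxohexacosan-26-olide
Conditions: [Ir(dF(CF3)ppy)2(5,5′-d(CF3)bpy)]PF6 (2 mol %), 2,4,6-collidine (5 equiv), MeCN–CH2Cl2 1:1, 2 mM, 450 nm LEDs, rt, degassed, no H-atom donor
Reagents that add atoms: none
Why: Proposed new method: the photoexcited Ir(III) complex and collidine remove the hydroxyl hydrogen of 8 by concerted proton-coupled electron transfer, and the tertiary C22 alkoxy radical undergoes β-scission of a ring C22–C17 bond (the two ring bonds are equivalent) to give the C22 ketone and a primary radical at C17. This nucleophilic radical adds to the unsubstituted C16 terminus of the 1,1-disubstituted vinyl sulfone, and the electrophilic α-sulfonyl C15 radical is reduced by Ir(II) and protonated by collidinium, so the overall change is a redox-neutral isomerisation. The closest known reaction types are the light-driven ring-opening of cycloalkanols with Giese trapping or ring expansion of the distal radical, and the tin hydride-mediated endo macrocyclisation of ω-iodoalkyl acrylates. The only ring closed is the 27-membered lactone, in 27-endo-trig mode, while the six-membered carbocycle is opened. The one new stereocentre (C15) is set without control by protonation and is deleted in step 6. The step needs ring scission to beat exocyclic C22–C23 scission and the 1,5-hydrogen shift from C25, and ring closure to beat oligomerisation and premature quenching; the two equivalent ring bonds, the inductively deactivated C25–H next to the acyloxy-bearing C26, the polar medium, the 2 mM dilution, the absence of any hydrogen-atom donor and the sulfone on C15 (rate and choice of terminus) should secure this.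

**Step 6**
Reactants: 9 (±)-15-(phenylsulfonyl)-22-oxohexacosan-26-olide
Product: 10 22-keto-26-hexacosanolide (1-oxacycloheptacosane-2,23-dione)
Conditions: 6% Na(Hg), Na2HPO4, THF–MeOH, −20 → 0 °C
Reagents that add atoms: none
Why: Reductive desulfonylation by single-electron transfer: the sulfone radical anion should expel benzenesulfinate and the C15 radical is reduced and protonated, while the phosphate buffer and low temperature spare the dialkyl ketone and the lactone.

**Compound list**
1 | 1,5-dibromopentane | BrCCCCCBr | starting material
2 | oxan-2-one (δ-valerolactone) | O=C1CCCCO1 | starting material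
3 | pentane-1,5-diylbis(magnesium bromide) | Br[Mg]CCCCC[Mg]Br | intermediate
4 | 1-(4-hydroxybutyl)cyclohexan-1-ol | OCCCCC1(O)CCCCC1 | intermediate
5 | hexadec-15-ynoic acid | C#CCCCCCCCCCCCCCC(=O)O | starting material
6 | 15-(phenylsulfanyl)hexadec-15-enoic acid | C=C(Sc1ccccc1)CCCCCCCCCCCCCC(=O)O | intermediate
7 | 4-(1-hydroxycyclohexyl)butyl 15-(phenylsulfanyl)hexadec-15-enoate | C=C(Sc1ccccc1)CCCCCCCCCCCCCC(=O)OCCCCC2(O)CCCCC2 | intermediate
8 | 4-(1-hydroxycyclohexyl)butyl 15-(phenylsulfonyl)hexadec-15-enoate | C=C(S(=O)(=O)c1ccccc1)CCCCCCCCCCCCCC(=O)OCCCCC2(O)CCCCC2 | intermediate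
9 | (±)-15-(phenylsulfonyl)-22-oxohexacosan-26-olide [16-(phenylsulfonyl)-1-oxacycloheptacosane-2,23-dione, racemic] | O=C1CCCCCCC(S(=O)(=O)c2ccccc2)CCCCCCCCCCCCCC(=O)OCCCC1 | intermediate
10 | 22-keto-26-hexacosanolide (1-oxacycloheptacosane-2,23-dione) | O=C1CCCCCCCCCCCCCCCCCCCCC(=O)OCCCC1 | target

**Step count and risks**
Total steps: 6. Longest linear sequence: 5 (steps 2, 3, 4, 5, 6).

Most likely to fail:

1. Step 5 (proposed new method). The alkoxy radical may partition into exocyclic C–C scission or 1,5-hydrogen transfer. The ring-opened radical may also re-close reversibly and drain into these leaks, or oligomerise, before the slow 27-membered ring closure. Photochemical quenching may be inefficient at the dilution required. Fallback (known chemistry, sets out from 2, returns at 10): oxan-2-one 2 would be opened with N,O-dimethylhydroxylamine hydrochloride/AlMe3 in CH2Cl2 to 5-hydroxy-N-methoxy-N-methylpentanamide F1, which with hex-5-enylmagnesium bromide (2.5 equiv, THF, 0 °C) should give 11-hydroxyundec-1-en-7-one F2. The same Grignard reagent would be coupled with 11-bromoundecanoic acid (Li2CuCl4 cat., THF, −10 °C) to heptadec-16-enoic acid F3. Carbodiimide esterification of F2 with F3 should give 5-oxoundec-10-en-1-yl heptadec-16-enoate F4. Ring-closing metathesis (second-generation Ru benzylidene catalyst, CH2Cl2, 1 mM, reflux) should then form the same C16–C17 bond as an alkene in 22-oxohexacos-16-en-26-olide F5 (E/Z mixture), and hydrogenation (H2, Pd/C, EtOAc) should give 10.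

2. Step 6. The ketone may be over-reduced or the lactone opened by methanolysis while the C–S bond is cleaved, or cleavage may stop short. Fallback (sets out from 9, returns at 10): the over-reduction is accepted and corrected. SmI2/HMPA in THF–MeOH (−20 °C) should cleave the sulfone and reduce the ketone to 22-hydroxyhexacosan-26-olide F6, and Dess–Martin periodinane (CH2Cl2, rt) should restore the ketone to give 10.

3. Step 2. Markovnikov regiocontrol may be lost, a second thiol may add, or the double bond may migrate into the chain. Fallback (sets out from 5, returns at 8): the sulfur is introduced directly at the sulfone level. Au(I)-catalysed Markovnikov addition of benzenesulfinic acid to 5 should give 15-(phenylsulfonyl)hexadec-15-enoic acid F7, which is esterified with 4 under the conditions of step 3 to give 8, replacing steps 2–4.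

**Further compounds**
F1 | step 5 | 5-hydroxy-N-methoxy-N-methylpentanamide | CON(C)C(=O)CCCCO
F2 | step 5 | 11-hydroxyundec-1-en-7-one | C=CCCCCC(=O)CCCCO
F3 | step 5 | heptadec-16-enoic acid | C=CCCCCCCCCCCCCCCC(=O)O
F4 | step 5 | 5-oxoundec-10-en-1-yl heptadec-16-enoate | C=CCCCCC(=O)CCCCOC(=O)CCCCCCCCCCCCCCC=C
F5 | step 5 | 22-oxohexacos-16-en-26-olide (E/Z mixture) | O=C1CCCCC=CCCCCCCCCCCCCCCC(=O)OCCCC1
F6 | step 6 | 22-hydroxyhexacosan-26-olide (racemic) | OC1CCCCCCCCCCCCCCCCCCCCC(=O)OCCCC1
F7 | step 2 | 15-(phenylsulfonyl)hexadec-15-enoic acid | C=C(S(=O)(=O)c1ccccc1)CCCCCCCCCCCCCC(=O)O
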